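All runs are calculated for an exercise; scatter was added.

Start from temperature: delta ran warmer than epsilon, and the two runs differ in how far the left-handed product leads. Here partner, which is single-handed, turns each substrate into the product of the same hand.

| setting | epsilon | delta | Friday's | Thursday's |
|---|---|---|---|---|
| left-handed substrate | 0.069 M | 0.069 M | 0.069 M | 0.069 M |
| right-handed substrate | 0.069 M | 0.069 M | 0.069 M | 0.069 M |
| partner | 1.2 equiv | 1.9 equiv | 0.800 equiv | 1.60 equiv |
| temperature | −25 °C | −10 °C | 0 °C | −20 °C |
| remark | run made earlier | run made earlier |  |  |
| time |  |  | 15 min | 5.0 min |

| run | time / min | left-handed product / % | right-handed product / % |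
|---|---|---|---|
| epsilon | 3.00 | 3 | 0 |
| epsilon | 6.00 | 3 | 2 |
| epsilon | 15.0 | 7 | 1 |
| epsilon | 30.0 | 11 | 3 |
| delta | 4.00 | 8 | 4 |
| delta | 8.00 | 19 | 5 |
| delta | 12.0 | 19 | 8 |
| delta | 15.0 | 23 | 6 |

(each reading ± 1.5 percentage points)

- which of the two ends with the higher excess of left-handed product over right-handed product ("neither" if they lie within 2 percentage points) (Friday's / Thursday's / neither)
- excess of left-handed product over right-handed product at the end, Friday's
- excess of left-handed product over right-handed product at the end, Thursday's

- partner is single-handed; left-handed substrate and right-handed substrate are mirror images of each other, charged as a racemate, each of them at the stated concentration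
- the earlier runs were read with a standard deviation of 1.5 percentage points
- an excess is below zero if the other one leads
- the handed part of partner does not stay in what it makes, so the products of the two hands are mirror images too

Add each run's readings, hand against hand, to damp the scatter. Epsilon gives a ratio of 4.00, and delta 3.00. At low conversion such a ratio tends to the selectivity factor. Take the natural log of epsilon's ratio over delta's: 0.288. Call this the span, the drop in log ratio from epsilon's temperature to delta's.

Assume the log ratio falls in step with temperature. The excess is the ratio less one, over the ratio plus one. Thursday's flask looks nearly like epsilon, 0.333 of a span warmer. That gives a ratio of 3.63 and an excess of 56.8%. Friday's flask stands 1.67 spans above epsilon, which gives 42.5%.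

Now count lifetimes. Delta's last reading, taken as pseudo-first-order decay of left-handed substrate, gives a lifetime of 24.3 min. Thursday's flask, colder and with less partner than delta, stops at 0.205 of that lifetime. Friday's flask, warmer and with less partner than delta, stops at 0.616 of it, a rough count, but larger than Thursday's. Commit to Thursday's, whose reckoned excess stands above Friday's. Hold its figure loosely: epsilon's right-handed sum is 6.00%, with a scatter of 3 percentage points.

The forecast names Thursday's, with 50% for Friday's and 58% for Thursday's, holding that “left reacts roughly 4 times faster than right”; its Friday's figure stands above mine.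

Friday's flask ends at 45.8% and Thursday's at 67.5%.

    partner + left-handed substrate → left-handed product (k = 0.0160 L mol⁻¹ s⁻¹, Ea = 46.0 kJ mol⁻¹)
    partner + right-handed substrate → right-handed product (k = 0.00520 L mol⁻¹ s⁻¹, Ea = 62.0 kJ mol⁻¹)
    2 partner → self-condensation product (k = 0.00450 L mol⁻¹ s⁻¹, Ea = 62.0 kJ mol⁻¹)
    partner → decomposition product (k = 5.60 × 10⁻⁷ s⁻¹, Ea = 90.0 kJ mol⁻¹)
    (constants at 0 °C)

Thursday's flask holds 4.82% left-handed product against 0.934% right-handed product, a ratio of 5.15 where the span gave 3.63. Use the span once more. A neighbour flask repeats Thursday's at −5 °C, 1.00 span warmer. Lower Thursday's simulated ratio by that span: the ratio becomes 3.87 and the excess 58.9%. The neighbour flask ends at 52.0%.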